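**Plan**
- Retrosynthesis: cut the ArCH2–C4 bond and the C11–OH bond together (o-quinone methide of grandinol + (−)-α-gurjunene + water); put a carbonyl helper on C3 of gurjunene and cut C2–C3 of the cyclopentanone; then cut C4–C5 (Claisen), C1=C5 (aldol condensation) and C1=C10 (olefination) back to (+)-2-carene.
- Forward: carene ozonolysis, two-carbon extension at C10, cycloheptene ring by aldol condensation, Claisen transfer of the C3–C4 unit to C5 leaving an exocyclic methylene on C1, cyclopentane ring by C2–C3 closure, removal of the C3 oxygen, arene joined last.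
- Feature used by the key event: in the cyclopentane ring (C1–C5) the methylenes C2 and C3 are neighbours, C3 on C4 and C2 on the ring-fusion carbon C1. With C3 as a formyl carbon and C2 as the end of an exocyclic C1=C2 alkene, C3–C4–C5–C1=C2 is a pent-4-enal, so the acyl carbon (polarity reversed on rhodium) can be joined to the alkene terminus.
- Feature used by the last event: the C4=C5 alkene of gurjunene lies next to the C6–C7–C11 cyclopropane, so C-alkylation at C4 opens that ring to the C5=C6 alkene and the C11 carbinol.
- Stereochemistry: C7 (and C6) from (+)-2-carene; C10 by ligand-controlled copper hydride reduction; C5 set anti to the CMe2 bridge in the Claisen step and relayed to C1 by cis hydroacylation; C4 by attack of the quinone methide on the H1 face of the cyclopentene.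

Key step: step 9

Remark: terpene carbons carry guaiane numbers (C1 ring-fusion CH, C2 and C3 cyclopentane CH2, C4 quaternary carbon, C5=C6 alkene, C7 CH bearing C11, C8, C9, C10 CH(CH3), C11 carbinol carbon). The biogenetic parent (−)-α-gurjunene has the C1, C7 and C10 configuration of the target and is therefore the intermediate aimed at.

**Step 1**
Reactants: 1 (+)-2-carene [(1S,6R)-3,7,7-trimethylbicyclo[4.1.0]hept-2-ene]
Product: 3 4-[(1R,3S)-3-(dimethoxymethyl)-2,2-dimethylcyclopropyl]butan-2-one, via keto aldehyde 2 (not isolated)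
Conditions: O3, CH2Cl2–MeOH, −78 °C; Me2S, −78 °C → rt; then HC(OMe)3, CeCl3·7H2O (cat.), MeOH, rt
Reagents that add atoms: ozone, [O-][O+]=O; trimethyl orthoformate, COC(OC)OC
Why: Ozonolysis with reductive work-up cleaves the only alkene to the cis keto aldehyde without touching the cyclopropane stereocentres, and lanthanide-catalysed acetalisation should take the aldehyde in preference to the methyl ketone.

**Step 2**
Reactants: 3 keto acetal; 4 triethyl phosphonoacetate
Product: 5 ethyl (2E)-5-[(1R,3S)-3-(dimethoxymethyl)-2,2-dimethylcyclopropyl]-3-methylpent-2-enoate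
Conditions: NaH, THF, 0 °C → reflux; E isomer separated by chromatography
Reagents that add atoms: none
Why: Horner–Wadsworth–Emmons olefination of the methyl ketone should give mainly the E trisubstituted enoate, which must be freed of the Z isomer because the two would be reduced to opposite configurations at C10.

**Step 3**
Reactants: 5 E-enoate
Product: 6 ethyl (3R)-5-[(1R,3S)-3-(dimethoxymethyl)-2,2-dimethylcyclopropyl]-3-methylpentanoate
Conditions: Cu(OAc)2·H2O (3 mol %), (S)-DTBM-SEGPHOS (3 mol %), (EtO)2MeSiH, t-BuOH, toluene, 0 °C → rt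
Reagents that add atoms: none
Why: Ligand-controlled copper hydride 1,4-reduction of a β,β-disubstituted enoate sets C10; the (S)-ligand is expected to give the 3R ester (the sense is to be checked on a model and the (R)-ligand used if needed), the cyclopropane being too remote to interfere.

**Step 4**
Reactants: 6 saturated ester
Product: 7 (3R)-5-[(1R,3S)-3-(dimethoxymethyl)-2,2-dimethylcyclopropyl]-3-methylpentanal
Conditions: i-Bu2AlH, CH2Cl2, −78 °C; Rochelle salt work-up
Reagents that add atoms: none
Why: Partial ester reduction at low temperature stops at the aluminium hemiacetal and should release the aldehyde on work-up, the acetal being inert to the hydride.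

**Step 5**
Reactants: 7 aldehyde acetal
Product: 9 (1S,4R,7R)-4,8,8-trimethylbicyclo[5.1.0]oct-2-ene-3-carbaldehyde, via dialdehyde 8 (not isolated)
Conditions: AcOH–H2O–THF, 40 °C; then (PhCH2)2NH·CF3CO2H (cat.), benzene, 60 °C, high dilution
Reagents that add atoms: none
Why: After acetal hydrolysis the enamine aldol condensation can go only one way, because only the C2 aldehyde is enolisable (C6 is a cyclopropane carbon), so C1 should add to C5 and dehydration should give the conjugated cycloheptene carbaldehyde with C10 untouched.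

**Step 6**
Reactants: 9 bicyclic enal
Product: 10 [(1S,4R,7R)-4,8,8-trimethylbicyclo[5.1.0]oct-2-en-3-yl]methanol
Conditions: NaBH4, CeCl3·7H2O, MeOH, 0 °C
Reagents that add atoms: none
Why: Luche conditions should give clean 1,2-reduction of the enal to the primary allylic alcohol.

**Step 7**
Reactants: 10 allylic alcohol; 11 triethyl orthopropionate
Product: 12 ethyl 2-[(1R,2R,4R,7R)-4,8,8-trimethyl-3-methylidenebicyclo[5.1.0]octan-2-yl]propanoate (both epimers at the propanoate carbon C4)
Conditions: EtCO2H (cat.), xylene, 140 °C, EtOH distilled off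
Reagents that add atoms: none
Why: Johnson–Claisen rearrangement should form the C4–C5 bond on the face of C5 away from the CMe2 bridge carbon C11 and move the alkene to the exocyclic C1=C2 position; the C4 epimers do not matter because C4 becomes sp2 in step 10.

**Step 8**
Reactants: 12 Claisen ester
Product: 13 2-[(1R,2R,4R,7R)-4,8,8-trimethyl-3-methylidenebicyclo[5.1.0]octan-2-yl]propanal
Conditions: i-Bu2AlH, toluene, −78 °C; Rochelle salt work-up
Reagents that add atoms: none
Why: Low-temperature partial reduction of the α-branched ester should give the pent-4-enal needed for the key step.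

**Step 9**
Reactants: 13 pent-4-enal
Product: 14 (1aR,4R,4aR,7aR,7bS)-1,1,4,7-tetramethyldecahydro-6H-cyclopropa[e]azulen-6-one (epimers at C4)
Conditions: [Rh(Ph2PCH2CH2PPh2)]BF4 (5 mol %, from [Rh(C7H8)(Ph2PCH2CH2PPh2)]BF4 and H2), CH2Cl2, 25 °C
Reagents that add atoms: none
Why: Monovalent rhodium inserts into the formyl C–H bond, the exocyclic C1=C2 alkene inserts into Rh–H with hydrogen going to C1 and rhodium to the terminal C2, and C–C reductive elimination from the six-membered rhodacycle joins C2 to the acyl carbon C3. The closest known reaction type is the rhodium-catalysed intramolecular hydroacylation of 4-substituted pent-4-enals to 3-substituted cyclopentanones, an umpolung of the aldehyde carbon. The cyclopentanone ring closes in a formally 5-endo-trig sense at the alkene, which the metallacycle pathway allows where polar or radical attack at C2 would be disfavoured. The one new stereocentre that is kept, C1, is set by hydride delivery from rhodium held by the C5 side chain, which should give the cis ring fusion (H1 syn to H5), the usual cis-3,4 outcome of this reaction; C5 was set in step 7 and C4 is erased in step 10. The step needs cyclisation to beat decarbonylation and migration of the exocyclic alkene, which the cationic chelating-diphosphine catalyst at room temperature should secure, and the cyclopropane, not being vinylic here, should be inert to rhodium.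

**Step 10**
Reactants: 14 cyclopentanone
Product: 16 (1aR,4R,4aR,7bS)-1,1,4,7-tetramethyl-1,1a,2,3,4,4a,5,7b-octahydro-6H-cyclopropa[e]azulen-6-one, via silyl enol ether 15 (not isolated)
Conditions: Me3SiCl, Et3N, DMF, 80 °C; then Pd(OAc)2 (1.05 equiv), MeCN, rt
Reagents that add atoms: none
Why: Equilibrating silylation should favour the more substituted C3=C4 enol ether, and Saegusa–Ito oxidation (palladation at C4 by divalent palladium, syn β-hydride loss of H5) should give the tetrasubstituted C4=C5 enone while C1 is untouched under these non-basic conditions.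

**Step 11**
Reactants: 16 enone
Product: 18 (1aR,4R,4aR,7bS)-1,1,4,7-tetramethyl-1a,2,3,4,4a,5,6,7b-octahydro-1H-cyclopropa[e]azulen-6-yl acetate (either carbinol epimer), via allylic alcohol 17 (not isolated)
Conditions: NaBH4, CeCl3·7H2O, MeOH, −20 °C; then Ac2O, pyridine, DMAP (cat.), CH2Cl2, 0 °C
Reagents that add atoms: acetic anhydride, CC(=O)OC(C)=O
Why: Luche 1,2-reduction followed by acetylation of the crude acid-sensitive allylic alcohol should give the acetate, whose carbinol configuration is lost in step 12.

**Step 12**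
Reactants: 18 allylic acetate
Product: 19 (−)-α-gurjunene [(1aR,4R,4aR,7bS)-1,1,4,7-tetramethyl-1a,2,3,4,4a,5,6,7b-octahydro-1H-cyclopropa[e]azulene]
Conditions: Pd(PPh3)4 (5 mol %), LiBHEt3, THF, 0 °C → rt
Reagents that add atoms: none
Why: Zerovalent palladium should ionise the acetate to a π-allyl complex over C3–C4–C5 and the borohydride should attack the less hindered secondary terminus C3, which keeps the tetrasubstituted C4=C5 alkene and returns C3 to the methylene level (Tsuji–Trost-type hydride substitution).

**Step 13**
Reactants: 20 2,4,6-trihydroxytoluene; 21 3-methylbutanoyl chloride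
Product: 22 3-methyl-1-(2,4,6-trihydroxy-3-methylphenyl)butan-1-one
Conditions: AlCl3, PhNO2–CH2Cl2, 0 → 50 °C; aq. HCl work-up
Reagents that add atoms: none
Why: Friedel–Crafts C-acylation of the phloroglucinol nucleus should give one product because the two free ring positions are equivalent.

**Step 14**
Reactants: 22 acylphloroglucinol
Product: 23 grandinol [2,4,6-trihydroxy-3-methyl-5-(3-methylbutanoyl)benzaldehyde]
Conditions: POCl3, DMF, EtOAc, 0 °C → rt; then H2O, 60 °C
Reagents that add atoms: N,N-dimethylformamide, CN(C)C=O; water, O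
Why: Vilsmeier–Haack formylation should take the only free position of the electron-rich ring, and hydrolysis of the iminium salt gives the aldehyde.

**Step 15**
Reactants: 19 (−)-α-gurjunene; 23 grandinol
Product: 25 2,4,6-trihydroxy-3-{[(1R,3aR,4R,7R)-7-(2-hydroxypropan-2-yl)-1,4-dimethyl-1,2,3,3a,4,5,6,7-octahydroazulen-1-yl]methyl}-5-(3-methylbutanoyl)benzaldehyde (target), via o-quinone methide 24 (not isolated)
Conditions: DDQ (1.0 equiv), MeNO2–H2O, 0 °C → rt, dark, 19 in excess
Reagents that add atoms: water, O
Why: DDQ should take hydride from the aryl methyl group to give quinone methide 24, whose methylene carbon is attacked by C4 of the alkene on the cyclopentene face that carries H1 (away from C10 and the body of the seven-membered ring), after which the C5 cyclopropylcarbinyl cation should open by C6–C11 cleavage to the C5=C6 alkene and water should capture the tertiary C11 cation (o-quinone methide alkylation of a terpene alkene with cyclopropylcarbinyl–homoallyl rearrangement).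

**Compound list**
1 | (+)-2-carene | CC1=C[C@H]2[C@@H](CC1)C2(C)C | starting material
2 | (1S,3R)-2,2-dimethyl-3-(3-oxobutyl)cyclopropane-1-carbaldehyde | CC(=O)CC[C@@H]1[C@@H](C1(C)C)C=O | intermediate
3 | 4-[(1R,3S)-3-(dimethoxymethyl)-2,2-dimethylcyclopropyl]butan-2-one | CC(=O)CC[C@@H]1[C@@H](C1(C)C)C(OC)OC | intermediate
4 | triethyl phosphonoacetate | CCOC(=O)CP(=O)(OCC)OCC | starting material
5 | ethyl (2E)-5-[(1R,3S)-3-(dimethoxymethyl)-2,2-dimethylcyclopropyl]-3-methylpent-2-enoate | CCOC(=O)/C=C(\C)CC[C@@H]1[C@@H](C1(C)C)C(OC)OC | intermediate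
6 | ethyl (3R)-5-[(1R,3S)-3-(dimethoxymethyl)-2,2-dimethylcyclopropyl]-3-methylpentanoate | CCOC(=O)C[C@H](C)CC[C@@H]1[C@@H](C1(C)C)C(OC)OC | intermediate
7 | (3R)-5-[(1R,3S)-3-(dimethoxymethyl)-2,2-dimethylcyclopropyl]-3-methylpentanal | O=CC[C@H](C)CC[C@@H]1[C@@H](C1(C)C)C(OC)OC | intermediate
8 | (1S,3R)-2,2-dimethyl-3-[(3R)-3-methyl-5-oxopentyl]cyclopropane-1-carbaldehyde | O=CC[C@H](C)CC[C@@H]1[C@@H](C1(C)C)C=O | intermediate
9 | (1S,4R,7R)-4,8,8-trimethylbicyclo[5.1.0]oct-2-ene-3-carbaldehyde | C[C@@H]1CC[C@@H]2[C@@H](C2(C)C)C=C1C=O | intermediate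
10 | [(1S,4R,7R)-4,8,8-trimethylbicyclo[5.1.0]oct-2-en-3-yl]methanol | C[C@@H]1CC[C@@H]2[C@@H](C2(C)C)C=C1CO | intermediate
11 | triethyl orthopropionate | CCC(OCC)(OCC)OCC | starting material
12 | ethyl 2-[(1R,2R,4R,7R)-4,8,8-trimethyl-3-methylidenebicyclo[5.1.0]octan-2-yl]propanoate (epimers at the propanoate carbon) | C[C@@H]1CC[C@@H]2[C@@H](C2(C)C)[C@@H](C1=C)C(C)C(=O)OCC | intermediate
13 | 2-[(1R,2R,4R,7R)-4,8,8-trimethyl-3-methylidenebicyclo[5.1.0]octan-2-yl]propanal (epimers at the α-carbon) | C[C@@H]1CC[C@@H]2[C@@H](C2(C)C)[C@@H](C1=C)C(C)C=O | intermediate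
14 | (1aR,4R,4aR,7aR,7bS)-1,1,4,7-tetramethyldecahydro-6H-cyclopropa[e]azulen-6-one (cis-fused, epimers at C7 of this name) | C[C@@H]1CC[C@@H]2[C@@H](C2(C)C)[C@@H]3C(C)C(=O)C[C@H]13 | intermediate
15 | trimethylsilyl enol ether of 14 (C6=C7 of the azulenone name) | C[C@@H]1CC[C@@H]2[C@@H](C2(C)C)[C@@H]3C(C)=C(O[Si](C)(C)C)C[C@H]13 | intermediate
16 | (1aR,4R,4aR,7bS)-1,1,4,7-tetramethyl-1,1a,2,3,4,4a,5,7b-octahydro-6H-cyclopropa[e]azulen-6-one | C[C@@H]1CC[C@@H]2[C@@H](C2(C)C)C3=C(C)C(=O)C[C@H]13 | intermediate
17 | (1aR,4R,4aR,7bS)-1,1,4,7-tetramethyl-1a,2,3,4,4a,5,6,7b-octahydro-1H-cyclopropa[e]azulen-6-ol (either carbinol epimer) | C[C@@H]1CC[C@@H]2[C@@H](C2(C)C)C3=C(C)C(O)C[C@H]13 | intermediate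
18 | acetate of 17 | C[C@@H]1CC[C@@H]2[C@@H](C2(C)C)C3=C(C)C(OC(C)=O)C[C@H]13 | intermediate
19 | (−)-α-gurjunene | C[C@@H]1CC[C@@H]2[C@@H](C2(C)C)C3=C(C)CC[C@H]13 | intermediate
20 | 2,4,6-trihydroxytoluene (2-methylbenzene-1,3,5-triol) | Cc1c(O)cc(O)cc1O | starting material
21 | 3-methylbutanoyl chloride | CC(C)CC(=O)Cl | starting material
22 | 3-methyl-1-(2,4,6-trihydroxy-3-methylphenyl)butan-1-one | CC(C)CC(=O)c1c(O)cc(O)c(C)c1O | intermediate
23 | grandinol | CC(C)CC(=O)c1c(O)c(C=O)c(O)c(C)c1O | intermediate
24 | 2,6-dihydroxy-3-methylidene-5-(3-methylbutanoyl)-4-oxocyclohexa-1,5-diene-1-carbaldehyde (one tautomer) | C=C1C(=O)C(C(=O)CC(C)C)=C(O)C(C=O)=C1O | intermediate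
25 | 2,4,6-trihydroxy-3-{[(1R,3aR,4R,7R)-7-(2-hydroxypropan-2-yl)-1,4-dimethyl-1,2,3,3a,4,5,6,7-octahydroazulen-1-yl]methyl}-5-(3-methylbutanoyl)benzaldehyde | CC(C)CC(=O)c1c(O)c(C=O)c(O)c(C[C@@]2(C)CC[C@H]3C2=C[C@H](C(C)(C)O)CC[C@H]3C)c1O | target

**Step count and risks**
Total step count: 15. Longest linear sequence: 13 steps (steps 1–12 and 15, from 1 to 25).

Steps most likely to fail:

Step 15. The C5 cyclopropylcarbinyl cation may be captured by the neighbouring phenolate oxygen (chroman formation) instead of opening and being hydrated. The quinone methide may approach the other face of C4, since C11 of the cyclopropane also lies on the H1 face. DDQ may oxidise the terpene. The fallback sets out from 19 and 23 and comes back at 25. The union is run on purpose as an inverse-demand hetero-Diels–Alder reaction under dry conditions (DDQ, dry MeNO2, molecular sieves) to give the chroman F1, in which the methylene is on C4 and a phenol oxygen on C5; either ortho oxygen may close and both isomers converge. After purification the tertiary cyclopropylcarbinyl aryl ether bond C5–O of the chroman F1 is ionised in a separate short solvolysis (wet (CF3)2CHOH, or dilute CF3CO2H in THF–H2O, 0 °C), so that the ring opens to the C5=C6 alkene and water adds at C11 to give 25. The exposure to acid is kept short because 25 can close back to a chroman.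

Step 9. The acyl rhodium hydride may lose CO, the exocyclic alkene may migrate into the ring, or the ring fusion may form trans. The fallback sets out from 12 and comes back at 14, and it makes the same C2–C3 bond by a polar closure. Hydroboration–oxidation of the exocyclic alkene (9-BBN, THF; NaBO3·4H2O) should deliver H1 on the face away from the C5 side chain and the C10 methyl and give ethyl 2-[(1S,2S,3R,4R,7R)-3-(hydroxymethyl)-4,8,8-trimethylbicyclo[5.1.0]octan-2-yl]propanoate F2. Iodination (I2, PPh3, imidazole, CH2Cl2) gives the iodo ester F3. SmI2 with catalytic Fe(PhCOCHCOPh)3 (THF, −30 °C → rt) should turn the iodo ester F3 into ketone 14 by intramolecular nucleophilic acyl substitution of the ester by the C2 organosamarium.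

Step 5. The dialdehyde may oligomerise in place of closing the seven-membered ring, and the formyl-bearing cyclopropane carbon may epimerise. The fallback sets out from 7 and comes back at 10, closing the ring by alkene metathesis instead. α-Methylenation of 7 (aqueous CH2O, pyrrolidine, EtCO2H, i-PrOH, 45 °C) gives (3R)-5-[(1R,3S)-3-(dimethoxymethyl)-2,2-dimethylcyclopropyl]-3-methyl-2-methylidenepentanal F4. Luche reduction (NaBH4, CeCl3·7H2O, MeOH) gives the allylic alcohol F5. Acetal hydrolysis (pyridinium p-toluenesulfonate, acetone–H2O) gives the hydroxy aldehyde F6. Methylenation (Ph3P=CH2, THF, 0 °C) gives the vinylcyclopropane diene F7. Ring-closing metathesis of the diene F7 (second-generation Grubbs catalyst, CH2Cl2, 40 °C, high dilution) should give 10.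

**Further compounds**
F1 | step 15 | chroman from 19 and 24: CH2 on C4, pyran oxygen on C5 (cis to CH2), cyclopropane intact; pyran oxygen on the ring carbon between the CH2-bearing and the formyl-bearing carbons | C[C@@H]1CC[C@@H]2[C@@H](C2(C)C)[C@]34Oc5c(C=O)c(O)c(C(=O)CC(C)C)c(O)c5C[C@@]3(C)CC[C@H]14
F2 | step 9 | ethyl 2-[(1S,2S,3R,4R,7R)-3-(hydroxymethyl)-4,8,8-trimethylbicyclo[5.1.0]octan-2-yl]propanoate | C[C@@H]1CC[C@@H]2[C@@H](C2(C)C)[C@@H]([C@@H]1CO)C(C)C(=O)OCC
F3 | step 9 | ethyl 2-[(1S,2R,3R,4R,7R)-3-(iodomethyl)-4,8,8-trimethylbicyclo[5.1.0]octan-2-yl]propanoate | C[C@@H]1CC[C@@H]2[C@@H](C2(C)C)[C@@H]([C@@H]1CI)C(C)C(=O)OCC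
F4 | step 5 | (3R)-5-[(1R,3S)-3-(dimethoxymethyl)-2,2-dimethylcyclopropyl]-3-methyl-2-methylidenepentanal | O=CC(=C)[C@H](C)CC[C@@H]1[C@@H](C1(C)C)C(OC)OC
F5 | step 5 | (3R)-5-[(1R,3S)-3-(dimethoxymethyl)-2,2-dimethylcyclopropyl]-3-methyl-2-methylidenepentan-1-ol | OCC(=C)[C@H](C)CC[C@@H]1[C@@H](C1(C)C)C(OC)OC
F6 | step 5 | (1S,3R)-3-[(3R)-4-(hydroxymethyl)-3-methylpent-4-enyl]-2,2-dimethylcyclopropane-1-carbaldehyde | OCC(=C)[C@H](C)CC[C@@H]1[C@@H](C1(C)C)C=O
F7 | step 5 | (3R)-5-[(1R,3S)-3-ethenyl-2,2-dimethylcyclopropyl]-3-methyl-2-methylidenepentan-1-ol | OCC(=C)[C@H](C)CC[C@@H]1[C@@H](C1(C)C)C=C
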